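**Retrosynthetic overview**

- The strategy rests on ring B of the naphthalene (C1, C2, C3, C4, C4a, C8a): C2 lies between C1, which carries the 4-methoxyphenyl group, and C3, which carries nitrogen. Taking C2 out leaves the five-membered ring of a 3-aryl-2-aminoindene.
- Key disconnection: C1–C2 and C2–C3. Both bonds form when CBr2 is inserted into the C=C bond of Boc-enecarbamate 10 (five- to six-membered ring expansion). The bromine left on C2 is then exchanged for nitrogen, and Boc removal, bis-formylation and debenzylation finish the target.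
- Enecarbamate 10 comes from 1-aryl-2-indanone 8 and tert-butyl carbamate 9; 8 from 3-arylindene 6 by epoxidation and 1,2-hydride shift; 6 from 5,6-bis(benzyloxy)indan-1-one 3 and aryl Grignard reagent 4.
- Ring order: catechol ring A and the five-membered ring are bought as indanone 1, the anisyl ring is attached in step 3, and the only ring made is ring B, by expansion in step 6.

Key step: step 6

Remarks: the target is achiral, so intermediates 5, 7, 8 and 12 are racemic and their stereocentres are erased later. 4-Methoxyphenylmagnesium bromide is taken as the commercial THF solution. Benzyl ethers replace the methyl ethers of 1 so that the catechol can be freed at the end without touching the anisole methyl ether.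

**Route**

Step 1
Reactants: 1 5,6-dimethoxyindan-1-one
Product: 2 5,6-dihydroxyindan-1-one
Conditions: BBr3 (3 equiv), CH2Cl2, −78 °C to rt; MeOH, then H2O
Reagents that add atoms: none
Why: BBr3 demethylation of aryl methyl ethers (Lewis acid complexation, then bromide attack on the methyl group) should free both phenols, while the aryl ketone only binds the Lewis acid reversibly.

Step 2
Reactants: 2 5,6-dihydroxyindan-1-one
Product: 3 5,6-bis(benzyloxy)indan-1-one
Conditions: BnBr (2.4 equiv), K2CO3 (3 equiv), DMF, 60 °C
Reagents that add atoms: benzyl bromide, BrCc1ccccc1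
Why: Williamson ether synthesis; K2CO3 deprotonates the catechol hydroxyls but not the ketone α-CH2, so alkylation should occur on oxygen only.

Step 3
Reactants: 3 5,6-bis(benzyloxy)indan-1-one; 4 4-methoxyphenylmagnesium bromide
Product: 6 5,6-bis(benzyloxy)-3-(4-methoxyphenyl)-1H-indene, via tertiary carbinol 5 (not isolated)
Conditions: 4 (1.4 equiv), THF, 0 °C to rt; 1 M HCl; then TsOH·H2O (2 mol %), toluene, 50 °C
Reagents that add atoms: none
Why: Grignard 1,2-addition to the aryl ketone followed by acid-catalysed E1 dehydration through the anisyl-stabilised benzylic cation should give the conjugated endocyclic alkene, which erases the carbinol stereocentre.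

Step 4
Reactants: 6 5,6-bis(benzyloxy)-3-(4-methoxyphenyl)-1H-indene
Product: 8 racemic 5,6-bis(benzyloxy)-1-(4-methoxyphenyl)indan-2-one, via indene oxide 7 (not isolated)
Conditions: mCPBA (1.05 equiv), NaHCO3, CH2Cl2, 0 °C; aq. Na2S2O3; then BF3·OEt2 (10 mol %), CH2Cl2, −20 °C
Reagents that add atoms: meta-chloroperoxybenzoic acid (mCPBA), OOC(=O)c1cccc(Cl)c1
Why: Prilezhaev epoxidation of the electron-rich trisubstituted alkene followed by Meinwald rearrangement: the C–O bond at the diaryl-substituted carbon ionises and a 1,2-hydride shift from the neighbouring carbon places the carbonyl at C2 and the aryl group at C1 (any hydroxy ester from acid opening of the epoxide should pass through the same cation).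

Step 5
Reactants: 8 racemic 5,6-bis(benzyloxy)-1-(4-methoxyphenyl)indan-2-one; 9 tert-butyl carbamate
Product: 10 tert-butyl N-[5,6-bis(benzyloxy)-3-(4-methoxyphenyl)-1H-inden-2-yl]carbamate
Conditions: 9 (3 equiv), PPTS (10 mol %), 4 Å MS, toluene, 80 °C, argon
Reagents that add atoms: none
Why: Acid-catalysed condensation of a ketone with a primary carbamate (enecarbamate formation, as practised on 2-tetralones and 2-indanones); the N-acyl imine should tautomerise towards the doubly benzylic C1, giving the tetrasubstituted alkene conjugated with both aryl rings, and the sieves remove the water.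

Step 6
Reactants: 10 tert-butyl N-[5,6-bis(benzyloxy)-3-(4-methoxyphenyl)-1H-inden-2-yl]carbamate; 11 bromoform
Product: 13 tert-butyl N-[6,7-bis(benzyloxy)-3-bromo-4-(4-methoxyphenyl)naphthalen-2-yl]carbamate, via dibromocyclopropane adduct 12 (not isolated)
Conditions: 11 (3 equiv), 50% aq. NaOH, BnEt3NCl (10 mol %), toluene, 0 °C to rt
Reagents that add atoms: none
Why: Dibromocarbene, formed by α-elimination from tribromomethanide at the phase boundary, adds as an electrophile in a concerted [2+1] cheletropic step to the C2=C3 enecarbamate bond of 10, the most electron-rich π bond present, to give cyclopropane 12. The cyclopropane bond shared with the five-membered ring then breaks in a disrotatory two-electron electrocyclic opening as the bromide lying over that ring departs, pushed by the nitrogen lone pair at one terminus and by the 4-methoxyphenyl group at the other, so the CBr carbon ends up between the aryl-bearing and the nitrogen-bearing carbon (bonds C1–C2 and C2–C3 in target numbering). Base then removes a proton from the former methylene carbon, the only ring position that carries one, and the new ring becomes aromatic with the second bromine still on the inserted carbon. The closest known reactions are the dihalocarbene conversion of indenes into 2-halonaphthalenes and the dihalocarbene ring expansions of indoles, enamines and enamides. Ring B is therefore closed by expansion and not by an end-to-end cyclisation, no stereocentre survives (the two of 12 are erased on aromatisation), and the position of bromine is fixed by the connectivity of the cyclopropane. The step needs chemoselectivity for the enecarbamate alkene over the alkoxy-substituted arenes and the N–H bond, which the high nucleophilicity of the amino-substituted alkene and a limited excess of bromoform at 0 °C should secure.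

Step 7
Reactants: 13 tert-butyl N-[6,7-bis(benzyloxy)-3-bromo-4-(4-methoxyphenyl)naphthalen-2-yl]carbamate
Product: 14 tert-butyl N-[3-amino-6,7-bis(benzyloxy)-4-(4-methoxyphenyl)naphthalen-2-yl]carbamate
Conditions: CuI (20 mol %), L-proline (40 mol %), K2CO3 (2 equiv), 28% aq. NH3, DMSO, 60 °C, sealed tube, argon
Reagents that add atoms: ammonia, N
Why: Ullmann–Goldberg-type copper-catalysed amination with aqueous ammonia, known for 2-halophenyl carbamates; the neighbouring carbamate N–H should chelate copper and speed insertion into the flanked C–Br bond, the small nucleophile tolerates the hindrance, and the moderate temperature should keep the product from closing to a cyclic urea.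

Step 8
Reactants: 14 tert-butyl N-[3-amino-6,7-bis(benzyloxy)-4-(4-methoxyphenyl)naphthalen-2-yl]carbamate
Product: 15 6,7-bis(benzyloxy)-1-(4-methoxyphenyl)naphthalene-2,3-diamine
Conditions: 4 M HCl in dioxane, CH2Cl2, 0 °C to rt; degassed aq. NaHCO3; used at once
Reagents that add atoms: none
Why: Acidolytic Boc cleavage (loss of the tert-butyl cation, then decarboxylation); benzyl aryl ethers and the anisole methyl ether should be stable to anhydrous HCl at rt.

Step 9
Reactants: 15 6,7-bis(benzyloxy)-1-(4-methoxyphenyl)naphthalene-2,3-diamine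
Product: 16 N,N'-[6,7-bis(benzyloxy)-1-(4-methoxyphenyl)naphthalene-2,3-diyl]diformamide
Conditions: acetic formic anhydride (6 equiv, preformed from HCO2H and Ac2O), pyridine, THF, −20 to 0 °C
Reagents that add atoms: acetic formic anhydride, CC(=O)OC=O
Why: N-formylation with a mixed anhydride, which transfers its more electrophilic formyl group; excess reagent at low temperature with pyridine as buffer should acylate both amines before the mono-formamide can cyclodehydrate to the naphthimidazole.

Step 10
Reactants: 16 N,N'-[6,7-bis(benzyloxy)-1-(4-methoxyphenyl)naphthalene-2,3-diyl]diformamide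
Product: 17 Melanocin E, N,N'-[6,7-dihydroxy-1-(4-methoxyphenyl)naphthalene-2,3-diyl]diformamide
Conditions: H2 (1 atm), 10% Pd/C, THF/MeOH, rt; filtration under argon
Reagents that add atoms: none
Why: Catalytic hydrogenolysis of the two benzyl aryl ethers over palladium on carbon; the formamides, the anisole methyl ether and the naphthalene should be inert at 1 atm and rt.

**Compound list**

1 | 5,6-dimethoxyindan-1-one | COc1cc2CCC(=O)c2cc1OC | starting material
2 | 5,6-dihydroxyindan-1-one | O=C1CCc2cc(O)c(O)cc12 | intermediate
3 | 5,6-bis(benzyloxy)indan-1-one | O=C1CCc2cc(OCc3ccccc3)c(OCc3ccccc3)cc12 | intermediate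
4 | 4-methoxyphenylmagnesium bromide (THF solution) | COc1ccc([Mg]Br)cc1 | starting material
5 | racemic 5,6-bis(benzyloxy)-1-(4-methoxyphenyl)indan-1-ol (formed in the flask) | COc1ccc(cc1)C1(O)CCc2cc(OCc3ccccc3)c(OCc3ccccc3)cc12 | intermediate
6 | 5,6-bis(benzyloxy)-3-(4-methoxyphenyl)-1H-indene | COc1ccc(cc1)C1=CCc2cc(OCc3ccccc3)c(OCc3ccccc3)cc12 | intermediate
7 | racemic 2,3-epoxide of 6, epoxide cis-fused to the five-membered ring, aryl on the epoxide carbon next to the arene (formed in the flask) | COc1ccc(cc1)C12OC1Cc1cc(OCc3ccccc3)c(OCc3ccccc3)cc12 | intermediate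
8 | racemic 5,6-bis(benzyloxy)-1-(4-methoxyphenyl)indan-2-one | COc1ccc(cc1)C1C(=O)Cc2cc(OCc3ccccc3)c(OCc3ccccc3)cc12 | intermediate
9 | tert-butyl carbamate | CC(C)(C)OC(N)=O | starting material
10 | tert-butyl N-[5,6-bis(benzyloxy)-3-(4-methoxyphenyl)-1H-inden-2-yl]carbamate | COc1ccc(cc1)C1=C(NC(=O)OC(C)(C)C)Cc2cc(OCc3ccccc3)c(OCc3ccccc3)cc12 | intermediate
11 | bromoform | BrC(Br)Br | starting material
12 | racemic tert-butyl N-[3,4-bis(benzyloxy)-1,1-dibromo-1a-(4-methoxyphenyl)-1,1a,6,6a-tetrahydrocyclopropa[a]inden-6a-yl]carbamate, cis-fused (formed in the flask) | COc1ccc(cc1)C12c3cc(OCc4ccccc4)c(OCc4ccccc4)cc3CC1(NC(=O)OC(C)(C)C)C2(Br)Br | intermediate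
13 | tert-butyl N-[6,7-bis(benzyloxy)-3-bromo-4-(4-methoxyphenyl)naphthalen-2-yl]carbamate | COc1ccc(cc1)-c1c(Br)c(NC(=O)OC(C)(C)C)cc2cc(OCc3ccccc3)c(OCc3ccccc3)cc12 | intermediate
14 | tert-butyl N-[3-amino-6,7-bis(benzyloxy)-4-(4-methoxyphenyl)naphthalen-2-yl]carbamate | COc1ccc(cc1)-c1c(N)c(NC(=O)OC(C)(C)C)cc2cc(OCc3ccccc3)c(OCc3ccccc3)cc12 | intermediate
15 | 6,7-bis(benzyloxy)-1-(4-methoxyphenyl)naphthalene-2,3-diamine | COc1ccc(cc1)-c1c(N)c(N)cc2cc(OCc3ccccc3)c(OCc3ccccc3)cc12 | intermediate
16 | N,N'-[6,7-bis(benzyloxy)-1-(4-methoxyphenyl)naphthalene-2,3-diyl]diformamide | COc1ccc(cc1)-c1c(NC=O)c(NC=O)cc2cc(OCc3ccccc3)c(OCc3ccccc3)cc12 | intermediate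
17 | Melanocin E, N,N'-[6,7-dihydroxy-1-(4-methoxyphenyl)naphthalene-2,3-diyl]diformamide | COc1ccc(-c2c(NC=O)c(NC=O)cc3cc(O)c(O)cc23)cc1 | target

**Step count**

Total step count: 10. Longest linear sequence: 10 steps (1 to 17).

**Steps most likely to fail**

1. Step 6 (key step). Under hydroxide the carbamate N–H and the indene CH2 of 10 are deprotonated, so the carbene may be captured at nitrogen or at the carbanion instead of adding across the alkene. The electron-rich naphthalene product may take up a second carbene, and water may trap the ring-opened cation before proton loss. Migration of the double bond of 10 before carbene addition would be harmless: bromine would then sit on the other side of the nitrogen-bearing carbon, and both carbons end as C–N in 15.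
 Fallback, setting out from 8 and coming back at 15: the ring expansion is run on an oxygen-substituted alkene and both nitrogens are brought in afterwards.
 - Ketone 8 is silylated (TBSOTf, Et3N, CH2Cl2, 0 °C) to the silyl enol ether tert-butyl{[5,6-bis(benzyloxy)-3-(4-methoxyphenyl)-1H-inden-2-yl]oxy}dimethylsilane F1.
 - Dibromocarbene (CHBr3, KOtBu, hexane/THF, −30 °C to rt) adds to give the siloxy dibromocyclopropane F2. This should open with loss of bromide and of the silyl group and tautomerise to 6,7-bis(benzyloxy)-3-bromo-4-(4-methoxyphenyl)naphthalen-2-ol F3, the known ring expansion of silyl enol ethers to α-halo enones.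
 - Tf2O and pyridine (CH2Cl2, 0 °C) give 6,7-bis(benzyloxy)-3-bromo-4-(4-methoxyphenyl)naphthalen-2-yl trifluoromethanesulfonate F4.
 - Double Buchwald–Hartwig coupling with benzophenone imine (Pd2(dba)3, BINAP, Cs2CO3, toluene, 100 °C) at the bromide and the triflate gives 6,7-bis(benzyloxy)-N,N'-bis(diphenylmethylene)-1-(4-methoxyphenyl)naphthalene-2,3-diamine F5.
 - 2 M HCl in THF at rt hydrolyses both imines to diamine 15.

2. Step 7. Insertion of copper into the C–Br bond, which is flanked by the twisted anisyl ring and the carbamate, may be too slow at 60 °C. At higher temperature hydrodebromination, or ring closure of the new amine onto the Boc carbonyl, may take over.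
 Fallback, setting out from 13 and coming back at 14: a polar organometallic route in place of cross-coupling.
 - MeLi (1.1 equiv) and then t-BuLi (2.2 equiv) in THF at −78 °C deprotonate the carbamate and exchange bromine for lithium, giving tert-butyl N-lithio-N-[6,7-bis(benzyloxy)-3-lithio-4-(4-methoxyphenyl)naphthalen-2-yl]carbamate F6, an ortho-lithiated N-Boc anilide of the well-behaved type.
 - Tosyl azide transfers the azido group to carbon, giving tert-butyl N-[3-azido-6,7-bis(benzyloxy)-4-(4-methoxyphenyl)naphthalen-2-yl]carbamate F7.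
 - Staudinger reduction (PPh3, THF/H2O, rt) gives 14.

3. Step 5. Loss of the tert-butyl group from the carbamate under warm acid, or self-condensation and air oxidation of the readily enolised ketone 8, may outrun the condensation.
 Fallback, setting out from 8 and coming back at 10:
 - Deprotonation at the doubly benzylic C1–H and O-sulfonylation (KN(SiMe3)2, PhNTf2, THF, −78 °C) give 5,6-bis(benzyloxy)-3-(4-methoxyphenyl)-1H-inden-2-yl trifluoromethanesulfonate F8.
 - Palladium-catalysed amidation of the enol triflate with 9 (Pd2(dba)3, Xantphos, Cs2CO3, dioxane, 80 °C) gives 10 under non-acidic conditions.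

**Further compounds**

F1 | step 6 | tert-butyl{[5,6-bis(benzyloxy)-3-(4-methoxyphenyl)-1H-inden-2-yl]oxy}dimethylsilane | COc1ccc(cc1)C1=C(O[Si](C)(C)C(C)(C)C)Cc2cc(OCc3ccccc3)c(OCc3ccccc3)cc12
F2 | step 6 | racemic 3,4-bis(benzyloxy)-1,1-dibromo-6a-(tert-butyldimethylsilyloxy)-1a-(4-methoxyphenyl)-1,1a,6,6a-tetrahydrocyclopropa[a]indene (formed in the flask) | COc1ccc(cc1)C12c3cc(OCc4ccccc4)c(OCc4ccccc4)cc3CC1(O[Si](C)(C)C(C)(C)C)C2(Br)Br
F3 | step 6 | 6,7-bis(benzyloxy)-3-bromo-4-(4-methoxyphenyl)naphthalen-2-ol | COc1ccc(cc1)-c1c(Br)c(O)cc2cc(OCc3ccccc3)c(OCc3ccccc3)cc12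
F4 | step 6 | 6,7-bis(benzyloxy)-3-bromo-4-(4-methoxyphenyl)naphthalen-2-yl trifluoromethanesulfonate | COc1ccc(cc1)-c1c(Br)c(OS(=O)(=O)C(F)(F)F)cc2cc(OCc3ccccc3)c(OCc3ccccc3)cc12
F5 | step 6 | 6,7-bis(benzyloxy)-N,N'-bis(diphenylmethylene)-1-(4-methoxyphenyl)naphthalene-2,3-diamine | COc1ccc(cc1)-c1c(N=C(c3ccccc3)c3ccccc3)c(N=C(c3ccccc3)c3ccccc3)cc2cc(OCc3ccccc3)c(OCc3ccccc3)cc12
F6 | step 7 | tert-butyl N-lithio-N-[6,7-bis(benzyloxy)-3-lithio-4-(4-methoxyphenyl)naphthalen-2-yl]carbamate (formed in the flask) | COc1ccc(cc1)-c1c([Li])c(N([Li])C(=O)OC(C)(C)C)cc2cc(OCc3ccccc3)c(OCc3ccccc3)cc12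
F7 | step 7 | tert-butyl N-[3-azido-6,7-bis(benzyloxy)-4-(4-methoxyphenyl)naphthalen-2-yl]carbamate | COc1ccc(cc1)-c1c(N=[N+]=[N-])c(NC(=O)OC(C)(C)C)cc2cc(OCc3ccccc3)c(OCc3ccccc3)cc12
F8 | step 5 | 5,6-bis(benzyloxy)-3-(4-methoxyphenyl)-1H-inden-2-yl trifluoromethanesulfonate | COc1ccc(cc1)C1=C(OS(=O)(=O)C(F)(F)F)Cc2cc(OCc3ccccc3)c(OCc3ccccc3)cc12
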